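The readings come from a simulation for substances that don't exist, noise included.

Time was what I looked at first when you asked for a quick number on Tuesday's flask and bet on more heat. Tuesday's X gained 16 percentage points between 8.00 min and 25.0 min, but 2.7 points between 25.0 min and 50.0 min, against a scatter of 1 point. I read that as a crossing: before it the clock governed X, and after it the charge did.

| flask | G | Z | temperature | remark | time |
|---|---|---|---|---|---|
| Tuesday's | 0.020 M | 0.016 M | 90 °C | the very flask that is asked about, followed so far |  |
| Monday's | 0.040 M | 0.016 M | 75 °C | run made earlier |  |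
| flask | 0.020 M | 0.0160 M | 90 °C |  | 80 min |

- Tuesday's (time / min: X / %): 8.00: 26.1; 15.0: 35.9; 25.0: 42.2; 30.0: 42.7; 40.0: 46.6; 50.0: 44.9
- Monday's (time / min: X / %): 5.00: 10.5; 10.0: 15.0; 15.0: 17.1; 20.0: 16.0; 25.0: 18.4; 30.0: 18.8

(scatter of a reading: 1 percentage point)

- X taken out counts as made
- additions bring no volume worth counting

- maple: at 80 min raise the temperature by 15 K, then wait 80 min
- ash: at 80 min take out 90% of the X then present, then wait 80 min
- elm: at 80 min add Z, 50.0% of the amount charged, then wait 80 min
- oak: change nothing and wait 80 min more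

- X, in percent of the G first charged, at 80 min
- the remedy with the largest gain of X, or "none" below 2 percentage points (maple / ash / elm / oak / none)
- X present, with what was taken out counted in, in percent of the G first charged, after ash
- X present, with what was taken out counted in, in percent of the G first charged, after oak

The charge I watched was Z, the limiting reagent, since 0.0160 M stood below 0.020 M of G. Tuesday's last two readings gave 0.572, and I carried this as the yield on Z, the X formed per Z charged. Monday's colder run, with more G, read 0.465.

With that yield I put Tuesday's flask at 45.8% at 80 min. Neither oak nor ash adds Z, and I kept both at that figure. Elm's extra Z, spent at the same yield, gave me 23 points more, so I chose elm.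

The forecast gave 46%, elm, 56% for ash and 46.5% for oak, in the words “So elm is the robust choice.” On ash it stood above my figure.

Tuesday's flask gave 50.2% at 80 min, and elm led with 15 points. Ash came to 53.3% with the X taken out counted in, and oak to 53.3%.

    G ⇌ L (K = 0.737, k = 0.0920 s⁻¹, Ea = 105 kJ mol⁻¹, ΔH = −28.0 kJ mol⁻¹)
    Z + L → X (k = 0.192 M⁻¹ s⁻¹, Ea = 68.0 kJ mol⁻¹)
    Z + J ⇌ Q (K = 190 M⁻¹, k = 0.579 M⁻¹ s⁻¹, Ea = 71.0 kJ mol⁻¹, ΔH = −57.0 kJ mol⁻¹)
    L ⇌ E (K = 0.698, k = 0.00344 s⁻¹, Ea = 105 kJ mol⁻¹, ΔH = −40.0 kJ mol⁻¹)
    G → D (k = 2.17 × 10⁻⁶ s⁻¹, Ea = 121 kJ mol⁻¹)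
    Z + L → J (k = 0.0883 M⁻¹ s⁻¹, Ea = 46.0 kJ mol⁻¹)
    (constants at 90 °C)

Tuesday's flask still held 4.62% of its Z free at 80.0 min. Its yield on Z had reached 0.628 by then, above my 0.572. On the neighbour with 0.050 M of G, my yield gave 18.3%, and that flask stood at 21.9% with 0.0285% of its Z free.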